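The 14-membered carbocycle (numbered from the methylidene carbon C1 through CH2 C2–C4 to the methyl-bearing C5) is disconnected between C4 and C5. The key step exploits the vicinal C5 methyl/C6 acetoxy pair of this ring, the retron of a trans-2-methyloxirane: a sulfone-stabilised C4 carbanion opens a (5S,6R)-epoxide at its methyl terminus. One operation closes the macrocycle, sets C5 by inversion and frees the C6 hydroxyl. The precursor is an open chain with a phenylsulfonyl end, silyl ethers at C7 and C14, a silyl-capped C8 alkyne as masked methylene lactone and the epoxide, made by Sharpless epoxidation and Evans syn-aldol. Cyclocarbonylation, acetylation and Shi epoxidation finish the target.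

Key step: step 20

Remark (numbering): ring carbons are C1 (methylidene carbon), C2–C4 (CH2), C5 (CH–CH3), C6 (CH–OAc), C7 (CH–O of the lactone), C8 (lactone CH), C9 (CH2), C10/C11 (epoxide, CH3 on C11), C12–C13 (CH2), C14 (CH–OAc); lactone carbons are C15 (alpha), C16 (C=O), C17 (=CH2); intermediates keep these numbers and every descriptor is the CIP descriptor of the compound named.
Remark (assumption): the alkynyl–silicon bond is taken to survive the buffered amalgam reduction of step 21; if it is lost there, step 22 gives the same triol 36.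

Step 1
Reactants: 1 5-chloropent-1-yne
Product: 2 5-chloro-2-iodopent-1-ene
Conditions: NaI, TMSCl, H2O, MeCN, rt
Reagents that add atoms: sodium iodide, [Na+].[I-]
Why: Markovnikov hydroiodination of the terminal alkyne by hydrogen iodide generated in the flask should give the 2-iodoalkene and leave the primary chloride untouched.

Step 2
Reactants: 3 geranyl acetate
Product: 6 (2E)-3-methyl-6-oxohex-2-en-1-yl acetate, via 6,7-epoxygeranyl acetate 4 (not isolated), via 6,7-diol 5 (not isolated)
Conditions: mCPBA, CH2Cl2, 0 °C; then HIO4·2H2O, THF/H2O, 0 °C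
Reagents that add atoms: 3-chloroperoxybenzoic acid (mCPBA), OOC(=O)c1cccc(Cl)c1
Why: Prilezhaev epoxidation should occur at the electron-rich 6,7-alkene (the 2,3-alkene is deactivated by the allylic acetate) and periodic acid should then cleave the epoxide through its diol (Malaprade cleavage) to the aldehyde.

Step 3
Reactants: 6 (2E)-3-methyl-6-oxohex-2-en-1-yl acetate; 2 5-chloro-2-iodopent-1-ene
Product: 8 rac-(2E)-10-chloro-6-hydroxy-3-methyl-7-methylidenedec-2-en-1-yl acetate, via alkenylchromium dichloride 7 (not isolated)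
Conditions: CrCl2, NiCl2 (cat.), DMF, rt
Reagents that add atoms: none
Why: Nozaki–Hiyama–Kishi coupling, in which nickel catalysis turns the alkenyl iodide into an alkenylchromium reagent that adds only to the aldehyde, should tolerate the acetate and the alkyl chloride; the C14 carbinol forms racemic and is set in steps 4 and 5.

Step 4
Reactants: 8 rac-(2E)-10-chloro-6-hydroxy-3-methyl-7-methylidenedec-2-en-1-yl acetate
Product: 9 (2E)-10-chloro-3-methyl-7-methylidene-6-oxodec-2-en-1-yl acetate
Conditions: Dess–Martin periodinane, CH2Cl2, 0 °C to rt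
Reagents that add atoms: none
Why: Dess–Martin oxidation should convert the allylic alcohol into the alpha-methylene ketone under neutral conditions that spare this Michael acceptor.

Step 5
Reactants: 9 (2E)-10-chloro-3-methyl-7-methylidene-6-oxodec-2-en-1-yl acetate
Product: 10 (2E,6R)-10-chloro-6-hydroxy-3-methyl-7-methylidenedec-2-en-1-yl acetate
Conditions: (S)-2-methyl-CBS-oxazaborolidine (cat.), catecholborane, toluene, −78 °C
Reagents that add atoms: none
Why: Corey–Bakshi–Shibata reduction should give the (R)-alcohol at C14 by catalyst control, the alpha-branched alkenyl group acting as the large substituent in the catalyst–borane–ketone complex.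

Step 6
Reactants: 10 (2E,6R)-10-chloro-6-hydroxy-3-methyl-7-methylidenedec-2-en-1-yl acetate
Product: 11 (2E,6R)-6-(tert-butyldimethylsilyloxy)-10-chloro-3-methyl-7-methylidenedec-2-en-1-yl acetate
Conditions: TBSCl, imidazole, DMF, rt
Reagents that add atoms: tert-butyldimethylsilyl chloride, CC(C)(C)[Si](C)(C)Cl
Why: Silyl ether formation (imidazole-promoted silylation) protects the C14 hydroxyl for the basic and organometallic steps ahead.

Step 7
Reactants: 11 (2E,6R)-6-(tert-butyldimethylsilyloxy)-10-chloro-3-methyl-7-methylidenedec-2-en-1-yl acetate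
Product: 12 (2E,6R)-6-(tert-butyldimethylsilyloxy)-10-chloro-3-methyl-7-methylidenedec-2-en-1-ol
Conditions: K2CO3 (cat.), MeOH, 0 °C to rt
Reagents that add atoms: none
Why: Base-catalysed transesterification with methanol (Zemplén-type deacetylation) frees the allylic alcohol without touching the silyl ether or the chloride.

Step 8
Reactants: 12 (2E,6R)-6-(tert-butyldimethylsilyloxy)-10-chloro-3-methyl-7-methylidenedec-2-en-1-ol
Product: 13 (2E,6R)-1-bromo-6-(tert-butyldimethylsilyloxy)-10-chloro-3-methyl-7-methylidenedec-2-ene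
Conditions: CBr4, PPh3, CH2Cl2, 0 °C
Reagents that add atoms: carbon tetrabromide, BrC(Br)(Br)Br
Why: The Appel reaction turns the primary allylic alcohol into the bromide with retention of the (E)-alkene.

Step 9
Reactants: 13 (2E,6R)-1-bromo-6-(tert-butyldimethylsilyloxy)-10-chloro-3-methyl-7-methylidenedec-2-ene; 14 acetic acid
Product: 16 (4E,8R)-8-(tert-butyldimethylsilyloxy)-12-chloro-5-methyl-9-methylidenedodec-4-enoic acid, via dilithioacetate 15 (not isolated)
Conditions: LiN(iPr)2 (2 equiv per acetic acid), THF/HMPA, 0 to 35 °C; then 13, 0 °C to rt; then 1 M HCl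
Reagents that add atoms: none
Why: SN2 alkylation of the acetic acid dianion by the allylic bromide, which is far more reactive than the primary chloride, should add C8 and C15 as a carboxylic acid in one step.

Step 10
Reactants: 16 (4E,8R)-8-(tert-butyldimethylsilyloxy)-12-chloro-5-methyl-9-methylidenedodec-4-enoic acid; 17 (R)-4-benzyl-1,3-oxazolidin-2-one
Product: 19 (4R)-4-benzyl-3-[(4E,8R)-8-(tert-butyldimethylsilyloxy)-12-chloro-5-methyl-9-methylidenedodec-4-enoyl]-1,3-oxazolidin-2-one, via mixed pivalic anhydride 18 (not isolated)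
Conditions: PivCl, Et3N, THF, −20 °C; then 17, LiCl, rt
Reagents that add atoms: none
Why: N-Acylation of the oxazolidinone through the mixed anhydride installs the chiral auxiliary for the aldol step.

Step 11
Reactants: 20 (E)-but-2-en-1-ol
Product: 21 [(2S,3S)-3-methyloxiran-2-yl]methanol
Conditions: Ti(OiPr)4 (cat.), L-(+)-diisopropyl tartrate (cat.), t-BuOOH, 4 Å molecular sieves, CH2Cl2, −20 °C
Reagents that add atoms: tert-butyl hydroperoxide, CC(C)(C)OO
Why: Sharpless asymmetric epoxidation with the L-tartrate ester should deliver oxygen to one enantioface of the (E)-allylic alcohol and so set both oxirane stereocentres (the future C5 and C6).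

Step 12
Reactants: 21 [(2S,3S)-3-methyloxiran-2-yl]methanol
Product: 22 (2R,3S)-3-methyloxirane-2-carbaldehyde
Conditions: TEMPO (cat.), PhI(OAc)2, CH2Cl2, rt
Reagents that add atoms: none
Why: TEMPO-catalysed oxidation (oxoammonium mechanism) should stop at the aldehyde and leave the epoxide and its stereocentres intact.

Step 13
Reactants: 19 (4R)-4-benzyl-3-[(4E,8R)-8-(tert-butyldimethylsilyloxy)-12-chloro-5-methyl-9-methylidenedodec-4-enoyl]-1,3-oxazolidin-2-one; 22 (2R,3S)-3-methyloxirane-2-carbaldehyde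
Product: 24 (4R)-4-benzyl-3-[(2R,4E,8R)-8-(tert-butyldimethylsilyloxy)-12-chloro-2-{(R)-hydroxy[(2S,3S)-3-methyloxiran-2-yl]methyl}-5-methyl-9-methylidenedodec-4-enoyl]-1,3-oxazolidin-2-one, via dibutylboron enolate 23 (not isolated)
Conditions: Bu2BOTf, iPr2NEt, CH2Cl2, −78 to 0 °C; then 22, −78 to −10 °C; then pH 7 buffer, MeOH, H2O2, 0 °C
Reagents that add atoms: none
Why: Evans syn-aldol reaction, in which the (Z)-boron enolate reacts through a closed chair transition state on the face opposite the benzyl group, should set C7 and C8 by auxiliary control and override the weak facial bias of the trans-epoxy aldehyde.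

Step 14
Reactants: 24 (4R)-4-benzyl-3-[(2R,4E,8R)-8-(tert-butyldimethylsilyloxy)-12-chloro-2-{(R)-hydroxy[(2S,3S)-3-methyloxiran-2-yl]methyl}-5-methyl-9-methylidenedodec-4-enoyl]-1,3-oxazolidin-2-one
Product: 25 (4R)-4-benzyl-3-[(2R,4E,8R)-8-(tert-butyldimethylsilyloxy)-2-{(R)-(tert-butyldimethylsilyloxy)[(2R,3S)-3-methyloxiran-2-yl]methyl}-12-chloro-5-methyl-9-methylidenedodec-4-enoyl]-1,3-oxazolidin-2-one
Conditions: TBSOTf, 2,6-lutidine, CH2Cl2, −78 °C
Reagents that add atoms: tert-butyldimethylsilyl triflate, CC(C)(C)[Si](C)(C)OS(=O)(=O)C(F)(F)F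
Why: Silylation with the silyl triflate and a hindered base should protect the C7 hydroxyl at low temperature without opening the neighbouring epoxide.

Step 15
Reactants: 25 (4R)-4-benzyl-3-[(2R,4E,8R)-8-(tert-butyldimethylsilyloxy)-2-{(R)-(tert-butyldimethylsilyloxy)[(2R,3S)-3-methyloxiran-2-yl]methyl}-12-chloro-5-methyl-9-methylidenedodec-4-enoyl]-1,3-oxazolidin-2-one
Product: 26 (2S,4E,8R)-8-(tert-butyldimethylsilyloxy)-2-{(R)-(tert-butyldimethylsilyloxy)[(2R,3S)-3-methyloxiran-2-yl]methyl}-12-chloro-5-methyl-9-methylidenedodec-4-en-1-ol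
Conditions: LiBH4, MeOH (1 equiv), Et2O, 0 °C
Reagents that add atoms: none
Why: Reductive cleavage of the N-acyloxazolidinone by LiBH4 should give the primary alcohol and return the auxiliary while the epoxide and the chloride stay inert at 0 °C.

Step 16
Reactants: 26 (2S,4E,8R)-8-(tert-butyldimethylsilyloxy)-2-{(R)-(tert-butyldimethylsilyloxy)[(2R,3S)-3-methyloxiran-2-yl]methyl}-12-chloro-5-methyl-9-methylidenedodec-4-en-1-ol
Product: 27 (2R,4E,8R)-8-(tert-butyldimethylsilyloxy)-2-{(R)-(tert-butyldimethylsilyloxy)[(2R,3S)-3-methyloxiran-2-yl]methyl}-12-chloro-5-methyl-9-methylidenedodec-4-enal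
Conditions: Dess–Martin periodinane, pyridine, CH2Cl2, 0 °C to rt
Reagents that add atoms: none
Why: Pyridine-buffered Dess–Martin oxidation should give the alpha-branched aldehyde without epimerising C8 or eliminating the beta-silyloxy group.

Step 17
Reactants: 27 (2R,4E,8R)-8-(tert-butyldimethylsilyloxy)-2-{(R)-(tert-butyldimethylsilyloxy)[(2R,3S)-3-methyloxiran-2-yl]methyl}-12-chloro-5-methyl-9-methylidenedodec-4-enal
Product: 28 (3S,5E,9R)-9-(tert-butyldimethylsilyloxy)-3-{(R)-(tert-butyldimethylsilyloxy)[(2R,3S)-3-methyloxiran-2-yl]methyl}-13-chloro-6-methyl-10-methylidenetridec-5-en-1-yne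
Conditions: dimethyl (1-diazo-2-oxopropyl)phosphonate, K2CO3, MeOH, 0 °C to rt
Reagents that add atoms: dimethyl (1-diazo-2-oxopropyl)phosphonate (Ohira–Bestmann reagent), COP(=O)(OC)C(=[N+]=[N-])C(C)=O
Why: Ohira–Bestmann (Seyferth–Gilbert) homologation should convert the aldehyde into the terminal alkyne (C15≡C17) under mild carbonate conditions that preserve C8.

Step 18
Reactants: 28 (3S,5E,9R)-9-(tert-butyldimethylsilyloxy)-3-{(R)-(tert-butyldimethylsilyloxy)[(2R,3S)-3-methyloxiran-2-yl]methyl}-13-chloro-6-methyl-10-methylidenetridec-5-en-1-yne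
Product: 30 (3S,5E,9R)-9-(tert-butyldimethylsilyloxy)-3-{(R)-(tert-butyldimethylsilyloxy)[(2R,3S)-3-methyloxiran-2-yl]methyl}-13-chloro-6-methyl-10-methylidene-1-(trimethylsilyl)tridec-5-en-1-yne, via lithium acetylide 29 (not isolated)
Conditions: n-BuLi, THF, −78 °C; then TMSCl, −78 to 0 °C
Reagents that add atoms: chlorotrimethylsilane, C[Si](C)(C)Cl
Why: Deprotonation of the alkyne and C-silylation caps the only C–H acidic enough to compete with the sulfone in the ring closure.

Step 19
Reactants: 30 (3S,5E,9R)-9-(tert-butyldimethylsilyloxy)-3-{(R)-(tert-butyldimethylsilyloxy)[(2R,3S)-3-methyloxiran-2-yl]methyl}-13-chloro-6-methyl-10-methylidene-1-(trimethylsilyl)tridec-5-en-1-yne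
Product: 32 (3S,5E,9R)-9-(tert-butyldimethylsilyloxy)-3-{(R)-(tert-butyldimethylsilyloxy)[(2R,3S)-3-methyloxiran-2-yl]methyl}-6-methyl-10-methylidene-13-(phenylsulfonyl)-1-(trimethylsilyl)tridec-5-en-1-yne, via primary iodide 31 (not isolated)
Conditions: PhSO2Na, NaI (cat.), DMF, 70 °C
Reagents that add atoms: sodium benzenesulfinate, [Na+].[O-]S(=O)c1ccccc1
Why: SN2 displacement of the primary chloride by the sulfinate sulfur, accelerated by Finkelstein exchange in the flask, installs the carbanion-stabilising group while the hindered internal epoxide should be left alone.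

Step 20
Reactants: 32 (3S,5E,9R)-9-(tert-butyldimethylsilyloxy)-3-{(R)-(tert-butyldimethylsilyloxy)[(2R,3S)-3-methyloxiran-2-yl]methyl}-6-methyl-10-methylidene-13-(phenylsulfonyl)-1-(trimethylsilyl)tridec-5-en-1-yne
Product: 34 macrocyclic hydroxy sulfone: 14-membered carbocycle C1–C14 with 1-methylidene; 4-(phenylsulfonyl); 5-methyl; 6-hydroxy; 7-(tert-butyldimethylsilyloxy); 8-[(trimethylsilyl)ethynyl]; (10E)-11-methyl-10-ene; 14-(tert-butyldimethylsilyloxy); (5R,6R,7R,8S,14R); epimers at C4, via alpha-lithio sulfone 33 (not isolated)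
Conditions: n-BuLi, THF, −78 °C; then slow transfer into BF3·OEt2, THF (final about 0.002 M), −78 to −40 °C
Reagents that add atoms: none
Why: n-BuLi removes the proton alpha to the sulfone to give carbanion 33, and BF3·OEt2 then activates the oxirane so that C4 attacks its methyl-bearing carbon C5 in an intramolecular SN2 displacement that opens the three-membered ring and leaves the oxygen on C6. The closest known reaction type is the closure of 14-membered cembrane rings by attack of a sulfur-stabilised carbanion on an epoxide, combined with the BF3-assisted opening of 2,3-disubstituted epoxides by lithiated sulfones. The carbocycle closes in the 14-endo-tet mode (both oxirane carbons become ring members); the alternative 13-exo-tet attack at C6 is disfavoured because C6 is flanked by the silyloxy-bearing C7, which hinders it and deactivates it inductively. The new stereocentre C5 is set by inversion at the (5S)-oxirane carbon, so the epoxide from the Sharpless step controls it and the methyl ends up syn to the C6 hydroxyl as in the target, while C6 keeps its configuration and C4 forms as an inconsequential epimer mixture. The step needs ring closure to win over intermolecular coupling, which high dilution with the carbanion formed before it meets the Lewis acid should secure, and it needs chemoselectivity, which is secured because the alkyne is capped, both hydroxyls are silylated and the secondary oxirane should not ionise towards the C10=C11 alkene at −78 °C.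

Step 21
Reactants: 34 macrocyclic hydroxy sulfone (5R,6R,7R,8S,14R; C4 epimers)
Product: 35 macrocyclic alcohol: the ring of 34 with C4 as CH2; 6-hydroxy; 7- and 14-(tert-butyldimethylsilyloxy); 8-[(trimethylsilyl)ethynyl]; (5S,6R,7R,8S,10E,14R)
Conditions: sodium amalgam (Na/Hg), Na2HPO4, MeOH/THF, −20 °C
Reagents that add atoms: none
Why: Reductive desulfonylation by electron transfer from sodium amalgam cleaves the C–S bond and leaves C4 as the ring methylene.

Step 22
Reactants: 35 macrocyclic alcohol (5S,6R,7R,8S,10E,14R)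
Product: 36 macrocyclic triol: 1-methylidene; 5-methyl; 6,7,14-trihydroxy; 8-ethynyl; (10E)-11-methyl-10-ene; (5S,6R,7R,8S,14R)
Conditions: Bu4NF, THF, 0 °C to rt
Reagents that add atoms: none
Why: Fluoride-mediated desilylation should remove both silyl ethers and the alkynylsilane in one operation.

Step 23
Reactants: 36 macrocyclic triol (5S,6R,7R,8S,10E,14R)
Product: 37 diol lactone: 6,14-dihydroxy macrocycle with the cis-fused alpha-methylene gamma-lactone across C7–C8 (oxygen on C7; C15 on C8); (5S,6R,7R,8S,10E,14R)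
Conditions: PdI2 (cat.), PBu3 (cat.), CO (4 atm), MeCN, 75 °C
Reagents that add atoms: carbon monoxide, [C-]#[O+]
Why: Palladium-catalysed cyclocarbonylation of the homopropargylic alcohol (an alkoxycarbonylpalladium species from the C7 hydroxyl and CO adds across the alkyne and is protonated) should build the cis-fused alpha-methylene gamma-lactone with C7 and C8 untouched, five-membered closure through O7 being faster than six-membered closure through O6.

Step 24
Reactants: 37 diol lactone (5S,6R,7R,8S,10E,14R)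
Product: 38 6,14-diacetate of 37; (5S,6R,7R,8S,10E,14R)
Conditions: Ac2O, pyridine, DMAP (cat.), CH2Cl2, 0 °C to rt
Reagents that add atoms: acetic anhydride, CC(=O)OC(C)=O
Why: DMAP-catalysed acetylation esterifies both remaining secondary hydroxyls (C6 and C14).

Step 25
Reactants: 38 6,14-diacetate (5S,6R,7R,8S,10E,14R)
Product: 39 target CNP0323853.1; (5S,6R,7R,8S,10R,11R,14R)
Conditions: D-fructose-derived Shi ketone (cat.), KHSO5 (as Oxone), aq. K2CO3 buffer (pH 10.5), Bu4NHSO4 (cat.), MeCN/dimethoxymethane, 0 °C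
Reagents that add atoms: potassium peroxymonosulfate (KHSO5), [K+].[O-]S(=O)(=O)OO
Why: Shi epoxidation, in which the dioxirane of the D-fructose-derived ketone attacks the most electron-rich trisubstituted (E)-alkene through a spiro transition state, should give the (10R,11R)-epoxide by reagent control and spare the 1,1-disubstituted and the electron-poor alkenes.

Compound list
1 | 5-chloropent-1-yne | C#CCCCCl | starting material
2 | 5-chloro-2-iodopent-1-ene | C=C(I)CCCCl | intermediate
3 | geranyl acetate ((2E)-3,7-dimethylocta-2,6-dien-1-yl acetate) | CC(=O)OC/C=C(\C)CCC=C(C)C | starting material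
4 | 6,7-epoxygeranyl acetate (racemic) | CC(=O)OC/C=C(\C)CCC1OC1(C)C | intermediate
5 | (2E)-6,7-dihydroxy-3,7-dimethyloct-2-en-1-yl acetate (racemic) | CC(=O)OC/C=C(\C)CCC(O)C(C)(C)O | intermediate
6 | (2E)-3-methyl-6-oxohex-2-en-1-yl acetate | CC(=O)OC/C=C(\C)CCC=O | intermediate
7 | (5-chloropent-1-en-2-yl)chromium dichloride | C=C([Cr](Cl)Cl)CCCCl | intermediate
8 | rac-(2E)-10-chloro-6-hydroxy-3-methyl-7-methylidenedec-2-en-1-yl acetate | CC(=O)OC/C=C(\C)CCC(O)C(=C)CCCCl | intermediate
9 | (2E)-10-chloro-3-methyl-7-methylidene-6-oxodec-2-en-1-yl acetate | CC(=O)OC/C=C(\C)CCC(=O)C(=C)CCCCl | intermediate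
10 | (2E,6R)-10-chloro-6-hydroxy-3-methyl-7-methylidenedec-2-en-1-yl acetate | CC(=O)OC/C=C(\C)CC[C@@H](O)C(=C)CCCCl | intermediate
11 | (2E,6R)-6-(tert-butyldimethylsilyloxy)-10-chloro-3-methyl-7-methylidenedec-2-en-1-yl acetate | CC(=O)OC/C=C(\C)CC[C@@H](O[Si](C)(C)C(C)(C)C)C(=C)CCCCl | intermediate
12 | (2E,6R)-6-(tert-butyldimethylsilyloxy)-10-chloro-3-methyl-7-methylidenedec-2-en-1-ol | OC/C=C(\C)CC[C@@H](O[Si](C)(C)C(C)(C)C)C(=C)CCCCl | intermediate
13 | (2E,6R)-1-bromo-6-(tert-butyldimethylsilyloxy)-10-chloro-3-methyl-7-methylidenedec-2-ene | BrC/C=C(\C)CC[C@@H](O[Si](C)(C)C(C)(C)C)C(=C)CCCCl | intermediate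
14 | acetic acid | CC(=O)O | starting material
15 | dilithioacetate (dilithium salt of the acetic acid dianion) | [Li+].[Li+].[CH2-]C(=O)[O-] | intermediate
16 | (4E,8R)-8-(tert-butyldimethylsilyloxy)-12-chloro-5-methyl-9-methylidenedodec-4-enoic acid | OC(=O)CC/C=C(\C)CC[C@@H](O[Si](C)(C)C(C)(C)C)C(=C)CCCCl | intermediate
17 | (R)-4-benzyl-1,3-oxazolidin-2-one | O=C1OC[C@@H](Cc2ccccc2)N1 | starting material
18 | mixed anhydride of acid 16 and pivalic acid | CC(C)(C)C(=O)OC(=O)CC/C=C(\C)CC[C@@H](O[Si](C)(C)C(C)(C)C)C(=C)CCCCl | intermediate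
19 | (4R)-4-benzyl-3-[(4E,8R)-8-(tert-butyldimethylsilyloxy)-12-chloro-5-methyl-9-methylidenedodec-4-enoyl]-1,3-oxazolidin-2-one | O=C1OC[C@@H](Cc2ccccc2)N1C(=O)CC/C=C(\C)CC[C@@H](O[Si](C)(C)C(C)(C)C)C(=C)CCCCl | intermediate
20 | (E)-but-2-en-1-ol | C/C=C/CO | starting material
21 | [(2S,3S)-3-methyloxiran-2-yl]methanol | C[C@@H]1O[C@H]1CO | intermediate
22 | (2R,3S)-3-methyloxirane-2-carbaldehyde | C[C@@H]1O[C@H]1C=O | intermediate
23 | (Z)-dibutylboron enolate of imide 19 | O=C1OC[C@@H](Cc2ccccc2)N1/C(OB(CCCC)CCCC)=C/C/C=C(\C)CC[C@@H](O[Si](C)(C)C(C)(C)C)C(=C)CCCCl | intermediate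
24 | (4R)-4-benzyl-3-[(2R,4E,8R)-8-(tert-butyldimethylsilyloxy)-12-chloro-2-{(R)-hydroxy[(2S,3S)-3-methyloxiran-2-yl]methyl}-5-methyl-9-methylidenedodec-4-enoyl]-1,3-oxazolidin-2-one | O=C1OC[C@@H](Cc2ccccc2)N1C(=O)[C@H](C/C=C(\C)CC[C@@H](O[Si](C)(C)C(C)(C)C)C(=C)CCCCl)[C@@H](O)[C@@H]1O[C@H]1C | intermediate
25 | (4R)-4-benzyl-3-[(2R,4E,8R)-8-(tert-butyldimethylsilyloxy)-2-{(R)-(tert-butyldimethylsilyloxy)[(2R,3S)-3-methyloxiran-2-yl]methyl}-12-chloro-5-methyl-9-methylidenedodec-4-enoyl]-1,3-oxazolidin-2-one | O=C1OC[C@@H](Cc2ccccc2)N1C(=O)[C@H](C/C=C(\C)CC[C@@H](O[Si](C)(C)C(C)(C)C)C(=C)CCCCl)[C@@H](O[Si](C)(C)C(C)(C)C)[C@@H]1O[C@H]1C | intermediate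
26 | (2S,4E,8R)-8-(tert-butyldimethylsilyloxy)-2-{(R)-(tert-butyldimethylsilyloxy)[(2R,3S)-3-methyloxiran-2-yl]methyl}-12-chloro-5-methyl-9-methylidenedodec-4-en-1-ol | OC[C@H](C/C=C(\C)CC[C@@H](O[Si](C)(C)C(C)(C)C)C(=C)CCCCl)[C@@H](O[Si](C)(C)C(C)(C)C)[C@@H]1O[C@H]1C | intermediate
27 | (2R,4E,8R)-8-(tert-butyldimethylsilyloxy)-2-{(R)-(tert-butyldimethylsilyloxy)[(2R,3S)-3-methyloxiran-2-yl]methyl}-12-chloro-5-methyl-9-methylidenedodec-4-enal | O=C[C@H](C/C=C(\C)CC[C@@H](O[Si](C)(C)C(C)(C)C)C(=C)CCCCl)[C@@H](O[Si](C)(C)C(C)(C)C)[C@@H]1O[C@H]1C | intermediate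
28 | (3S,5E,9R)-9-(tert-butyldimethylsilyloxy)-3-{(R)-(tert-butyldimethylsilyloxy)[(2R,3S)-3-methyloxiran-2-yl]methyl}-13-chloro-6-methyl-10-methylidenetridec-5-en-1-yne | C#C[C@H](C/C=C(\C)CC[C@@H](O[Si](C)(C)C(C)(C)C)C(=C)CCCCl)[C@@H](O[Si](C)(C)C(C)(C)C)[C@@H]1O[C@H]1C | intermediate
29 | lithium acetylide of alkyne 28 | [Li]C#C[C@H](C/C=C(\C)CC[C@@H](O[Si](C)(C)C(C)(C)C)C(=C)CCCCl)[C@@H](O[Si](C)(C)C(C)(C)C)[C@@H]1O[C@H]1C | intermediate
30 | (3S,5E,9R)-9-(tert-butyldimethylsilyloxy)-3-{(R)-(tert-butyldimethylsilyloxy)[(2R,3S)-3-methyloxiran-2-yl]methyl}-13-chloro-6-methyl-10-methylidene-1-(trimethylsilyl)tridec-5-en-1-yne | C[Si](C)(C)C#C[C@H](C/C=C(\C)CC[C@@H](O[Si](C)(C)C(C)(C)C)C(=C)CCCCl)[C@@H](O[Si](C)(C)C(C)(C)C)[C@@H]1O[C@H]1C | intermediate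
31 | 13-iodo analogue of 30 (iodine in place of chlorine) | C[Si](C)(C)C#C[C@H](C/C=C(\C)CC[C@@H](O[Si](C)(C)C(C)(C)C)C(=C)CCCI)[C@@H](O[Si](C)(C)C(C)(C)C)[C@@H]1O[C@H]1C | intermediate
32 | (3S,5E,9R)-9-(tert-butyldimethylsilyloxy)-3-{(R)-(tert-butyldimethylsilyloxy)[(2R,3S)-3-methyloxiran-2-yl]methyl}-6-methyl-10-methylidene-13-(phenylsulfonyl)-1-(trimethylsilyl)tridec-5-en-1-yne | C[Si](C)(C)C#C[C@H](C/C=C(\C)CC[C@@H](O[Si](C)(C)C(C)(C)C)C(=C)CCCS(=O)(=O)c1ccccc1)[C@@H](O[Si](C)(C)C(C)(C)C)[C@@H]1O[C@H]1C | intermediate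
33 | 13-lithio derivative of sulfone 32 (alpha-lithio sulfone) | C[Si](C)(C)C#C[C@H](C/C=C(\C)CC[C@@H](O[Si](C)(C)C(C)(C)C)C(=C)CCC([Li])S(=O)(=O)c1ccccc1)[C@@H](O[Si](C)(C)C(C)(C)C)[C@@H]1O[C@H]1C | intermediate
34 | macrocyclic hydroxy sulfone: 14-membered carbocycle C1–C14 with 1-methylidene; 4-(phenylsulfonyl); 5-methyl; 6-hydroxy; 7-(tert-butyldimethylsilyloxy); 8-[(trimethylsilyl)ethynyl]; (10E)-11-methyl-10-ene; 14-(tert-butyldimethylsilyloxy); (5R,6R,7R,8S,14R); epimers at C4 | C=C1CCC(S(=O)(=O)c2ccccc2)[C@H](C)[C@@H](O)[C@H](O[Si](C)(C)C(C)(C)C)[C@H](C#C[Si](C)(C)C)C/C=C(\C)CC[C@H]1O[Si](C)(C)C(C)(C)C | intermediate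
35 | macrocyclic alcohol: the ring of 34 with C4 as CH2; 6-hydroxy; 7- and 14-(tert-butyldimethylsilyloxy); 8-[(trimethylsilyl)ethynyl]; (5S,6R,7R,8S,10E,14R) | C=C1CCC[C@H](C)[C@@H](O)[C@H](O[Si](C)(C)C(C)(C)C)[C@H](C#C[Si](C)(C)C)C/C=C(\C)CC[C@H]1O[Si](C)(C)C(C)(C)C | intermediate
36 | macrocyclic triol: 1-methylidene; 5-methyl; 6,7,14-trihydroxy; 8-ethynyl; (10E)-11-methyl-10-ene; (5S,6R,7R,8S,14R) | C=C1CCC[C@H](C)[C@@H](O)[C@H](O)[C@H](C#C)C/C=C(\C)CC[C@H]1O | intermediate
37 | diol lactone: 6,14-dihydroxy macrocycle with the cis-fused alpha-methylene gamma-lactone across C7–C8 (oxygen on C7; C15 on C8); (5S,6R,7R,8S,10E,14R) | C=C1CCC[C@H](C)[C@@H](O)[C@@H]2OC(=O)C(=C)[C@@H]2C/C=C(\C)CC[C@H]1O | intermediate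
38 | 6,14-diacetate of 37; (5S,6R,7R,8S,10E,14R) | C=C1CCC[C@H](C)[C@@H](OC(C)=O)[C@@H]2OC(=O)C(=C)[C@@H]2C/C=C(\C)CC[C@H]1OC(C)=O | intermediate
39 | target CNP0323853.1; (5S,6R,7R,8S,10R,11R,14R) | C=C1CCC[C@H](C)[C@@H](OC(C)=O)[C@@H]2OC(=O)C(=C)[C@@H]2C[C@H]2O[C@]2(C)CC[C@H]1OC(C)=O | target

Total step count: 25. Longest linear sequence: 22 steps (geranyl acetate 3 to 39 through steps 2–10 and 13–25).

Steps most likely to fail

Step 20 (ring closure). The stabilised carbanion may attack the internal epoxide too slowly at high dilution, so that intermolecular coupling or Lewis-acid-induced rearrangement of the epoxide takes over. The fallback sets out from chloride 30 and comes back to the route at 35. A Finkelstein exchange run with excess NaI in acetone should give iodide 31, this time isolated. Iodine–lithium exchange with t-BuLi in Et2O/pentane at −78 °C should then give the unstabilised primary alkyllithium F1. After dilution and addition of BF3·OEt2 this far stronger nucleophile should open the epoxide at C5 in the same stereochemical sense and give 35 directly, so that the sulfone steps 19 and 21 are not needed.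

Step 23 (cyclocarbonylation). Site selectivity may be poor: the lactone may close through the C6 hydroxyl to a six-membered ring, or that hydroxyl may add in conjugate fashion to the new methylene lactone under phosphine catalysis. The fallback sets out from 35 and comes back at 38. The C6 hydroxyl is acetylated first (Ac2O, pyridine, DMAP) to give the 6-O-acetyl compound F2. Bu4NF buffered with AcOH should remove the three silyl groups without acyl migration and give the 6-O-acetyl 7,14-diol F3. Cyclocarbonylation under the conditions of step 23 can then use only the C7 hydroxyl for a small ring and should give the 6-O-acetyl lactone F4, and acetylation of the C14 hydroxyl returns to 38.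

Step 25 (epoxidation). Facial selectivity may be poor, because the ring conformation may expose one face of the C10=C11 alkene so strongly that it overrides the chiral ketone. The fallback sets out from 38 and comes back at 39. If oxygen transfer prefers the wrong face, NBS in aqueous THF should form the bromonium ion on that same exposed face, and water should open it at the tertiary C11 from the other side to give the (10S,11R)-bromohydrin F5. DBU then closes the oxirane by backside displacement of bromide, which places the oxygen on the face that direct epoxidation avoids.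

Further compounds
F1 | step 20 | primary alkyllithium (lithium on C4) formed from iodide 31 | C[Si](C)(C)C#C[C@H](C/C=C(\C)CC[C@@H](O[Si](C)(C)C(C)(C)C)C(=C)CCC[Li])[C@@H](O[Si](C)(C)C(C)(C)C)[C@@H]1O[C@H]1C
F2 | step 23 | 6-O-acetyl derivative of 35 | C=C1CCC[C@H](C)[C@@H](OC(C)=O)[C@H](O[Si](C)(C)C(C)(C)C)[C@H](C#C[Si](C)(C)C)C/C=C(\C)CC[C@H]1O[Si](C)(C)C(C)(C)C
F3 | step 23 | 6-O-acetyl 7,14-diol with free 8-ethynyl group | C=C1CCC[C@H](C)[C@@H](OC(C)=O)[C@H](O)[C@H](C#C)C/C=C(\C)CC[C@H]1O
F4 | step 23 | 6-O-acetyl 14-hydroxy alpha-methylene gamma-lactone | C=C1CCC[C@H](C)[C@@H](OC(C)=O)[C@@H]2OC(=O)C(=C)[C@@H]2C/C=C(\C)CC[C@H]1O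
F5 | step 25 | (10S,11R)-10-bromo-11-hydroxy derivative of 38 | C=C1CCC[C@H](C)[C@@H](OC(C)=O)[C@@H]2OC(=O)C(=C)[C@@H]2C[C@H](Br)[C@](C)(O)CC[C@H]1OC(C)=O
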